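## Retrosynthetic overview

1. Target 32 ⇐ amine 30 (the C11=C13 methylene stored as CH2NMe2) ⇐ ynal–ketone 28, by cutting C1–C10 and O–C3 in one operation.
2. Enabling feature: in the furanone ring (O–C10–C1(=O)–C2=C3) the C1 ketone is the acyloin partner of the oxygen-bearing quaternary C10, and C3 is its β-carbon. The furanone plus the ten-membered carbocycle C1–C10 is therefore an isomer of a C10 methyl ketone and a C1–C2≡C3 ynal (benzoin bond C1–C10, oxa-Michael bond O–C3).
3. 28 ⇐ Z-vinyl iodide 25 + propargyl alcohol (C3–C4, Sonogashira); 25 ⇐ alcohol 19 + epoxy acid 23 (asymmetric epoxidation of angelyl alcohol).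
4. 19 ⇐ lactone 14 ⇐ anti-aldol (C6–C7) of succinate thioimide 7 with (Z)-3-iodobut-2-enal 4, Felkin methallylation (C8–C9), lactonisation; C11–C13 by aminomethylation.
5. Ring order: γ-lactone (step 8), epoxide (step 13, side chain), then in step 18 the ten-membered carbocycle and directly the furanone across it.

Key step: step 18

Remark 1: the germacrane locants of the target (C1–C15) are used for the corresponding atoms of all intermediates.

Remark 2 (assumption): the MgBr2·OEt2-catalysed anti-aldol of N-acylthiazolidinethiones is taken to use the same enolate face as the Evans syn aldol, so the (4S)-auxiliary gives the required C6/C7 configuration; if the sense is opposite, the (4R)-auxiliary is used.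

## Route

Step 1
Reactants: 1 but-2-yn-1-ol
Product: 3 (Z)-3-iodobut-2-en-1-ol, via cyclic alkenylaluminate 2 (not isolated)
Conditions: NaAlH2(OCH2CH2OMe)2, THF, 0 °C to rt; then I2, −78 to 0 °C
Reagents that add atoms: iodine, II
Why: Alkoxide-directed trans-hydroalumination of the propargylic alcohol places aluminium at C4 anti to the new hydrogen, and iodinolysis with retention should give the Z iodide (hydroalumination–iodination).

Step 2
Reactants: 3 (Z)-3-iodobut-2-en-1-ol
Product: 4 (Z)-3-iodobut-2-enal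
Conditions: MnO2, CH2Cl2, rt
Reagents that add atoms: none
Why: Allylic alcohol oxidation with MnO2 is neutral and should keep the Z geometry.

Step 3
Reactants: 5 (4S)-4-benzyl-1,3-thiazolidine-2-thione; 6 4-tert-butoxy-4-oxobutanoic acid
Product: 7 tert-butyl 4-[(4S)-4-benzyl-2-sulfanylidene-1,3-thiazolidin-3-yl]-4-oxobutanoate
Conditions: DCC, DMAP (cat.), CH2Cl2, 0 °C to rt
Reagents that add atoms: none
Why: Carbodiimide (Steglich-type) N-acylation of the thiazolidinethione.

Step 4
Reactants: 7 tert-butyl 4-[(4S)-4-benzyl-2-sulfanylidene-1,3-thiazolidin-3-yl]-4-oxobutanoate; 4 (Z)-3-iodobut-2-enal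
Product: 9 tert-butyl (3S,4R,5Z)-3-{[(4S)-4-benzyl-2-sulfanylidene-1,3-thiazolidin-3-yl]carbonyl}-4-hydroxy-6-iodohept-5-enoate, via trimethylsilyl ether 8 (not isolated)
Conditions: MgBr2·OEt2 (20 mol%), Et3N, Me3SiCl, EtOAc, rt; then 1 M HCl, THF
Reagents that add atoms: none
Why: Magnesium-halide-catalysed Evans anti-aldol reaction: soft enolisation gives the Z enolate of the thioimide, the (4S)-benzyl group shields one enolate face (sets C7) and the boat-like transition state with in situ silylation gives the anti relationship (sets C6).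

Step 5
Reactants: 9 tert-butyl (3S,4R,5Z)-3-{[(4S)-4-benzyl-2-sulfanylidene-1,3-thiazolidin-3-yl]carbonyl}-4-hydroxy-6-iodohept-5-enoate
Product: 10 tert-butyl (3S,4R,5Z)-3-{[(4S)-4-benzyl-2-sulfanylidene-1,3-thiazolidin-3-yl]carbonyl}-4-[(tert-butyldimethylsilyl)oxy]-6-iodohept-5-enoate
Conditions: tBuMe2SiOTf, 2,6-lutidine, CH2Cl2, −78 to 0 °C
Reagents that add atoms: tert-butyldimethylsilyl trifluoromethanesulfonate, CC(C)(C)[Si](C)(C)OS(=O)(=O)C(F)(F)F
Why: Silyl ether formation protects the C6 hydroxyl and keeps it from lactonising onto the ester.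

Step 6
Reactants: 10 tert-butyl (3S,4R,5Z)-3-{[(4S)-4-benzyl-2-sulfanylidene-1,3-thiazolidin-3-yl]carbonyl}-4-[(tert-butyldimethylsilyl)oxy]-6-iodohept-5-enoate
Product: 11 tert-butyl (3S,4R,5Z)-4-[(tert-butyldimethylsilyl)oxy]-3-formyl-6-iodohept-5-enoate
Conditions: iBu2AlH, CH2Cl2, −78 °C
Reagents that add atoms: none
Why: Partial reduction of the N-acylthiazolidinethione by iBu2AlH stops at the aldehyde through a stable tetrahedral aluminate and should leave the tert-butyl ester; the auxiliary is released.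

Step 7
Reactants: 11 tert-butyl (3S,4R,5Z)-4-[(tert-butyldimethylsilyl)oxy]-3-formyl-6-iodohept-5-enoate; 12 trimethyl(2-methylprop-2-en-1-yl)silane
Product: 13 tert-butyl (3R,4R,5Z)-4-[(tert-butyldimethylsilyl)oxy]-3-[(1S)-1-hydroxy-3-methylbut-3-en-1-yl]-6-iodohept-5-enoate
Conditions: BF3·OEt2, CH2Cl2, −78 °C
Reagents that add atoms: none
Why: Hosomi–Sakurai allylation under non-chelating activation: Felkin–Anh addition (C6 branch as the large group) and 1,3-anti induction from the β-silyloxy group reinforce each other and set C8.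

Step 8
Reactants: 13 tert-butyl (3R,4R,5Z)-4-[(tert-butyldimethylsilyl)oxy]-3-[(1S)-1-hydroxy-3-methylbut-3-en-1-yl]-6-iodohept-5-enoate
Product: 14 (4R,5S)-4-[(1R,2Z)-1-[(tert-butyldimethylsilyl)oxy]-3-iodobut-2-en-1-yl]-5-(2-methylprop-2-en-1-yl)oxolan-2-one
Conditions: camphorsulfonic acid (cat.), toluene, 60 °C
Reagents that add atoms: none
Why: Acid-catalysed intramolecular transesterification (γ-lactonisation) closes the trans-disubstituted lactone without touching a stereocentre.

Step 9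
Reactants: 14 (4R,5S)-4-[(1R,2Z)-1-[(tert-butyldimethylsilyl)oxy]-3-iodobut-2-en-1-yl]-5-(2-methylprop-2-en-1-yl)oxolan-2-one
Product: 16 (3S,4R,5S)-4-[(1R,2Z)-1-[(tert-butyldimethylsilyl)oxy]-3-iodobut-2-en-1-yl]-3-[(dimethylamino)methyl]-5-(2-methylprop-2-en-1-yl)oxolan-2-one, via lithium enolate 15 (not isolated)
Conditions: LiN(SiMe3)2, THF, −78 °C; then Eschenmoser's salt, −78 °C to rt
Reagents that add atoms: Eschenmoser's salt (N,N-dimethylmethyleneiminium iodide), C=[N+](C)C.[I-]
Why: Mannich aminomethylation of the lactone enolate should occur anti to the C7 substituent (C11, erased in step 19) and stores the future methylene as a β-amino lactone that is inert to carbenes and alkoxides.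

Step 10
Reactants: 16 (3S,4R,5S)-4-[(1R,2Z)-1-[(tert-butyldimethylsilyl)oxy]-3-iodobut-2-en-1-yl]-3-[(dimethylamino)methyl]-5-(2-methylprop-2-en-1-yl)oxolan-2-one
Product: 18 (3S,4R,5S)-4-[(1R,2Z)-1-[(tert-butyldimethylsilyl)oxy]-3-iodobut-2-en-1-yl]-3-[(dimethylamino)methyl]-5-(2-oxopropyl)oxolan-2-one, via ammonium trifluoroacetate 17 (not isolated)
Conditions: CF3CO2H (1.1 equiv), CH2Cl2/MeOH; O3, −78 °C; Me2S; aq NaHCO3
Reagents that add atoms: ozone, [O-][O+]=O
Why: Ozonolysis with reductive work-up should cleave the electron-rich 1,1-disubstituted alkene selectively (amine protected as its salt, iodoalkene deactivated) to give the C10 methyl ketone.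

Step 11
Reactants: 18 (3S,4R,5S)-4-[(1R,2Z)-1-[(tert-butyldimethylsilyl)oxy]-3-iodobut-2-en-1-yl]-3-[(dimethylamino)methyl]-5-(2-oxopropyl)oxolan-2-one
Product: 19 (3S,4S,5S)-3-[(dimethylamino)methyl]-4-[(1R,2Z)-1-hydroxy-3-iodobut-2-en-1-yl]-5-(2-oxopropyl)oxolan-2-one
Conditions: HF·pyridine, pyridine, THF, 0 °C to rt
Reagents that add atoms: none
Why: Fluoride desilylation under buffered conditions frees the C6 hydroxyl; the trans 8,12-lactone should be favoured over translactonisation to the cis 6,12-isomer.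

Step 12
Reactants: 20 angelic acid
Product: 21 (Z)-2-methylbut-2-en-1-ol
Conditions: LiAlH4, Et2O, 0 °C
Reagents that add atoms: none
Why: Hydride reduction of the acid to the allylic alcohol leaves the Z trisubstituted alkene untouched (LiAlH4 reduction).

Step 13
Reactants: 21 (Z)-2-methylbut-2-en-1-ol
Product: 22 [(2R,3S)-2,3-dimethyloxiran-2-yl]methanol
Conditions: Ti(OiPr)4 (10 mol%), D-(−)-diisopropyl tartrate (12 mol%), tBuOOH, 4 Å MS, CH2Cl2, −20 °C
Reagents that add atoms: tert-butyl hydroperoxide, CC(C)(C)OO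
Why: Sharpless asymmetric epoxidation: the D-(−)-tartrate should deliver oxygen to the face that gives the (2R,3S) epoxy alcohol, and the Z alkene fixes the relative configuration.

Step 14
Reactants: 22 [(2R,3S)-2,3-dimethyloxiran-2-yl]methanol
Product: 23 (2S,3S)-2,3-dimethyloxirane-2-carboxylic acid
Conditions: RuCl3·xH2O (2 mol%), NaIO4, MeCN/EtOAc/H2O, rt
Reagents that add atoms: water, O (the new carboxyl oxygen enters as the aldehyde hydrate); sodium periodate, [Na+].[O-]I(=O)(=O)=O (terminal oxygen source)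
Why: RuO4-catalysed oxidation of the primary alcohol to the acid leaves the epoxide and both stereocentres intact.

Step 15
Reactants: 19 (3S,4S,5S)-3-[(dimethylamino)methyl]-4-[(1R,2Z)-1-hydroxy-3-iodobut-2-en-1-yl]-5-(2-oxopropyl)oxolan-2-one; 23 (2S,3S)-2,3-dimethyloxirane-2-carboxylic acid
Product: 25 (1R,2Z)-1-[(2S,3R,4S)-4-[(dimethylamino)methyl]-5-oxo-2-(2-oxopropyl)oxolan-3-yl]-3-iodobut-2-en-1-yl (2S,3S)-2,3-dimethyloxirane-2-carboxylate, via mixed anhydride 24 (not isolated)
Conditions: 23, 2,4,6-Cl3C6H2COCl, Et3N, toluene, rt; then 19, DMAP, 40 °C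
Reagents that add atoms: none
Why: Yamaguchi esterification through the mixed 2,4,6-trichlorobenzoic anhydride should acylate the hindered allylic C6 hydroxyl with retention.

Step 16
Reactants: 25 (1R,2Z)-1-[(2S,3R,4S)-4-[(dimethylamino)methyl]-5-oxo-2-(2-oxopropyl)oxolan-3-yl]-3-iodobut-2-en-1-yl (2S,3S)-2,3-dimethyloxirane-2-carboxylate; 26 prop-2-yn-1-ol
Product: 27 (1S,2Z)-1-[(2S,3R,4S)-4-[(dimethylamino)methyl]-5-oxo-2-(2-oxopropyl)oxolan-3-yl]-6-hydroxy-3-methylhex-2-en-4-yn-1-yl (2S,3S)-2,3-dimethyloxirane-2-carboxylate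
Conditions: Pd(PPh3)2Cl2 (5 mol%), CuI (10 mol%), Et3N, THF, rt
Reagents that add atoms: none
Why: Sonogashira coupling forms C3–C4 with retention of the Z alkene geometry.

Step 17
Reactants: 27 (1S,2Z)-1-[(2S,3R,4S)-4-[(dimethylamino)methyl]-5-oxo-2-(2-oxopropyl)oxolan-3-yl]-6-hydroxy-3-methylhex-2-en-4-yn-1-yl (2S,3S)-2,3-dimethyloxirane-2-carboxylate
Product: 28 (1S,2Z)-1-[(2S,3R,4S)-4-[(dimethylamino)methyl]-5-oxo-2-(2-oxopropyl)oxolan-3-yl]-3-methyl-6-oxohex-2-en-4-yn-1-yl (2S,3S)-2,3-dimethyloxirane-2-carboxylate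
Conditions: MnO2, CH2Cl2, rt; used at once
Reagents that add atoms: none
Why: MnO2 oxidises the primary propargylic alcohol selectively to the ynal.

Step 18
Reactants: 28 (1S,2Z)-1-[(2S,3R,4S)-4-[(dimethylamino)methyl]-5-oxo-2-(2-oxopropyl)oxolan-3-yl]-3-methyl-6-oxohex-2-en-4-yn-1-yl (2S,3S)-2,3-dimethyloxirane-2-carboxylate
Product: 30 (6S,7R,8S,10S,11S)-13-(dimethylamino)-11,13-dihydro derivative of the target, via macrocyclic hydroxy ynone 29 (not isolated)
Conditions: aminoindanol-derived N-pentafluorophenyl triazolium tetrafluoroborate (20 mol%; enantiomer matched to the substrate), iPr2NEt (20 mol%), THF, 0.002 M, 40 °C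
Reagents that add atoms: none
Why: Proposed new method: the carbene adds to the C1 aldehyde, the resulting Breslow intermediate attacks the C10 ketone through C1 (10-exo-trig) to close the carbocycle as the α-hydroxy ynone 29 with release of the carbene, and the new C10 hydroxyl then adds across the ring to C3 of the bent C2≡C3 ynone (5-endo-dig oxa-Michael, carbene or amine as Brønsted base) to close the furanone. The closest known reaction types are the carbene-catalysed intramolecular aldehyde–ketone crossed benzoin cyclisation and the base- or carbene-mediated cyclisation of α'-hydroxy ynones to 3(2H)-furanones; their merger on an ynal to form a medium ring is not known. C10 is the only new stereocentre and is set in the C–C bond formation, its ketone face being selected by the chiral triazolylidene together with the turn imposed by the trans-lactone and the Z C4=C5 bond; because the benzoin step is reversible and the oxa-Michael step is not, the epimer whose hydroxyl can reach C3 should be drained. The step needs acyl-anion (C1) rather than redox or homoenolate (C3) reactivity of the ynal, which the electron-poor triazolium salt, the aprotic medium and the absence of alcohols should favour; Stetter addition and oxa-Michael addition to C13 are excluded by the CH2NMe2 mask, elimination of the lactone carboxylate from the β-acyloxy ketone by the weak amine base, and oligomerisation by high dilution.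

Step 19
Reactants: 30 (6S,7R,8S,10S,11S)-13-(dimethylamino)-11,13-dihydro derivative of the target
Product: 32 target CNP0258430.1, via quaternary ammonium iodide 31 (not isolated)
Conditions: MeI, MeCN, rt; then sat. aq NaHCO3, CH2Cl2, rt
Reagents that add atoms: none
Why: N-Methylation followed by Hofmann-type β-elimination regenerates the α-methylene lactone under conditions that should leave furanone, epoxide and ester untouched.

## Compound list

1 | but-2-yn-1-ol | CC#CCO | starting material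
2 | sodium 2,2-bis(2-methoxyethoxy)-3-methyl-2,5-dihydro-1,2-oxaaluminol-2-uide (cyclic alkenylaluminate) | CC1=CCO[Al-]1(OCCOC)OCCOC.[Na+] | intermediate
3 | (Z)-3-iodobut-2-en-1-ol | I/C(C)=C\CO | intermediate
4 | (Z)-3-iodobut-2-enal | I/C(C)=C\C=O | intermediate
5 | (4S)-4-benzyl-1,3-thiazolidine-2-thione | S=C1SC[C@H](Cc2ccccc2)N1 | starting material
6 | 4-tert-butoxy-4-oxobutanoic acid (mono-tert-butyl succinate) | OC(=O)CCC(=O)OC(C)(C)C | starting material
7 | tert-butyl 4-[(4S)-4-benzyl-2-sulfanylidene-1,3-thiazolidin-3-yl]-4-oxobutanoate | O=C(CCC(=O)OC(C)(C)C)N1C(=S)SC[C@@H]1Cc1ccccc1 | intermediate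
8 | O-trimethylsilyl ether of 9 | I/C(C)=C\[C@H](O[Si](C)(C)C)[C@H](CC(=O)OC(C)(C)C)C(=O)N1C(=S)SC[C@@H]1Cc1ccccc1 | intermediate
9 | tert-butyl (3S,4R,5Z)-3-{[(4S)-4-benzyl-2-sulfanylidene-1,3-thiazolidin-3-yl]carbonyl}-4-hydroxy-6-iodohept-5-enoate (anti-aldol; target configuration at C6 and C7) | I/C(C)=C\[C@H](O)[C@H](CC(=O)OC(C)(C)C)C(=O)N1C(=S)SC[C@@H]1Cc1ccccc1 | intermediate
10 | tert-butyldimethylsilyl ether of 9 | I/C(C)=C\[C@H](O[Si](C)(C)C(C)(C)C)[C@H](CC(=O)OC(C)(C)C)C(=O)N1C(=S)SC[C@@H]1Cc1ccccc1 | intermediate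
11 | tert-butyl (3S,4R,5Z)-4-[(tert-butyldimethylsilyl)oxy]-3-formyl-6-iodohept-5-enoate | I/C(C)=C\[C@H](O[Si](C)(C)C(C)(C)C)[C@H](CC(=O)OC(C)(C)C)C=O | intermediate
12 | trimethyl(2-methylprop-2-en-1-yl)silane | C=C(C)C[Si](C)(C)C | starting material
13 | tert-butyl (3R,4R,5Z)-4-[(tert-butyldimethylsilyl)oxy]-3-[(1S)-1-hydroxy-3-methylbut-3-en-1-yl]-6-iodohept-5-enoate | I/C(C)=C\[C@H](O[Si](C)(C)C(C)(C)C)[C@H](CC(=O)OC(C)(C)C)[C@@H](O)CC(C)=C | intermediate
14 | (4R,5S)-4-[(1R,2Z)-1-[(tert-butyldimethylsilyl)oxy]-3-iodobut-2-en-1-yl]-5-(2-methylprop-2-en-1-yl)oxolan-2-one (trans lactone) | C=C(C)C[C@@H]1OC(=O)C[C@H]1[C@@H](O[Si](C)(C)C(C)(C)C)/C=C(/C)I | intermediate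
15 | lithium enolate of 14 | C=C(C)C[C@@H]1OC([O-])=C[C@H]1[C@@H](O[Si](C)(C)C(C)(C)C)/C=C(/C)I.[Li+] | intermediate
16 | (3S,4R,5S)-4-[(1R,2Z)-1-[(tert-butyldimethylsilyl)oxy]-3-iodobut-2-en-1-yl]-3-[(dimethylamino)methyl]-5-(2-methylprop-2-en-1-yl)oxolan-2-one | C=C(C)C[C@@H]1OC(=O)[C@H](CN(C)C)[C@H]1[C@@H](O[Si](C)(C)C(C)(C)C)/C=C(/C)I | intermediate
17 | trifluoroacetate salt of 16 | C=C(C)C[C@@H]1OC(=O)[C@H](C[NH+](C)C)[C@H]1[C@@H](O[Si](C)(C)C(C)(C)C)/C=C(/C)I.[O-]C(=O)C(F)(F)F | intermediate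
18 | (3S,4R,5S)-4-[(1R,2Z)-1-[(tert-butyldimethylsilyl)oxy]-3-iodobut-2-en-1-yl]-3-[(dimethylamino)methyl]-5-(2-oxopropyl)oxolan-2-one | CC(=O)C[C@@H]1OC(=O)[C@H](CN(C)C)[C@H]1[C@@H](O[Si](C)(C)C(C)(C)C)/C=C(/C)I | intermediate
19 | (3S,4S,5S)-3-[(dimethylamino)methyl]-4-[(1R,2Z)-1-hydroxy-3-iodobut-2-en-1-yl]-5-(2-oxopropyl)oxolan-2-one | CC(=O)C[C@@H]1OC(=O)[C@H](CN(C)C)[C@H]1[C@@H](O)/C=C(/C)I | intermediate
20 | angelic acid, (Z)-2-methylbut-2-enoic acid | C/C=C(/C)C(=O)O | starting material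
21 | (Z)-2-methylbut-2-en-1-ol | C/C=C(/C)CO | intermediate
22 | [(2R,3S)-2,3-dimethyloxiran-2-yl]methanol | OC[C@@]1(C)O[C@H]1C | intermediate
23 | (2S,3S)-2,3-dimethyloxirane-2-carboxylic acid | OC(=O)[C@@]1(C)O[C@H]1C | intermediate
24 | (2S,3S)-2,3-dimethyloxirane-2-carboxylic 2,4,6-trichlorobenzoic anhydride | O=C(OC(=O)[C@@]1(C)O[C@H]1C)c1c(Cl)cc(Cl)cc1Cl | intermediate
25 | (1R,2Z)-1-[(2S,3R,4S)-4-[(dimethylamino)methyl]-5-oxo-2-(2-oxopropyl)oxolan-3-yl]-3-iodobut-2-en-1-yl (2S,3S)-2,3-dimethyloxirane-2-carboxylate | CC(=O)C[C@@H]1OC(=O)[C@H](CN(C)C)[C@H]1[C@@H](OC(=O)[C@@]1(C)O[C@H]1C)/C=C(/C)I | intermediate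
26 | prop-2-yn-1-ol | C#CCO | starting material
27 | (1S,2Z)-1-[(2S,3R,4S)-4-[(dimethylamino)methyl]-5-oxo-2-(2-oxopropyl)oxolan-3-yl]-6-hydroxy-3-methylhex-2-en-4-yn-1-yl (2S,3S)-2,3-dimethyloxirane-2-carboxylate | CC(=O)C[C@@H]1OC(=O)[C@H](CN(C)C)[C@H]1[C@@H](OC(=O)[C@@]1(C)O[C@H]1C)/C=C(/C)C#CCO | intermediate
28 | (1S,2Z)-1-[(2S,3R,4S)-4-[(dimethylamino)methyl]-5-oxo-2-(2-oxopropyl)oxolan-3-yl]-3-methyl-6-oxohex-2-en-4-yn-1-yl (2S,3S)-2,3-dimethyloxirane-2-carboxylate (ynal–ketone) | CC(=O)C[C@@H]1OC(=O)[C@H](CN(C)C)[C@H]1[C@@H](OC(=O)[C@@]1(C)O[C@H]1C)/C=C(/C)C#CC=O | intermediate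
29 | ten-membered α-hydroxy ynone (C1 ketone, C2≡C3, Z C4=C5, 10S tertiary alcohol) fused to the amino lactone and carrying the C6 epoxy ester | C[C@]1(O)C[C@@H]2OC(=O)[C@H](CN(C)C)[C@H]2[C@@H](OC(=O)[C@@]2(C)O[C@H]2C)/C=C(/C)C#CC1=O | intermediate
30 | (6S,7R,8S,10S,11S)-13-(dimethylamino)-11,13-dihydro derivative of the target | CN(C)C[C@H]1C(=O)O[C@H]2C[C@]3(C)OC(=CC3=O)/C(C)=C\[C@H](OC(=O)[C@@]3(C)O[C@H]3C)[C@H]12 | intermediate
31 | N-methyl quaternary ammonium iodide of 30 | C[N+](C)(C)C[C@H]1C(=O)O[C@H]2C[C@]3(C)OC(=CC3=O)/C(C)=C\[C@H](OC(=O)[C@@]3(C)O[C@H]3C)[C@H]12.[I-] | intermediate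
32 | CNP0258430.1, (6S,7R,8S,10S)-3,10-epoxy-1-oxogermacra-2,4Z,11(13)-trien-12,8-olide 6-[(2S,3S)-2,3-dimethyloxirane-2-carboxylate] | C=C1C(=O)O[C@H]2C[C@]3(C)OC(=CC3=O)/C(C)=C\[C@H](OC(=O)[C@@]3(C)O[C@H]3C)[C@H]12 | target

## Step count and risks

Total step count: 19. Longest linear sequence: 15 steps (1, 2, 4–11, 15–19); step 3 and steps 12–14 are side branches.

**Step 18 (most likely to fail).** The ynal-derived Breslow intermediate may divert to β-protonation (redox) or to attack through C3, the ketone face at C10 may be poorly differentiated, and ring closure may lose to oligomerisation. The fallback sets out from 18, before the epoxy ester is present because SmI2 would reduce it, and returns at 30. Sonogashira coupling of 18 with 26 should give the enynol F1, and MnO2 the ynal F2. SmI2-mediated ketyl–carbonyl (pinacol) macrocyclisation in THF at high dilution should give the ten-membered diol F3. MnO2 should oxidise only its secondary propargylic alcohol, giving the α'-hydroxy ynone F4, where C10 epimers are separated. AuCl3 (cat.) or Et2NH/EtOH should close the furanone to the silyl ether F5. HF·pyridine should give the alcohol F6, and Yamaguchi esterification with 23 rejoins the route at 30.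

**Step 4.** The β-iodo enal may isomerise from Z to E or be enolised at the γ-position under amine and Lewis acid, and the anti selectivity may be low for the succinate acyl group. The fallback sets out from 4 and returns at 11; it makes C7–C11 by alkylation instead of C6–C7 by aldol. A catalytic enantioselective Mukaiyama acetate aldol of 4 with 1-methoxy-1-(trimethylsilyloxy)ethene is used, with a chiral titanium Lewis acid from Ti(OiPr)4, a binaphthyl Schiff-base ligand and 3,5-di-tert-butylsalicylic acid (ligand enantiomer chosen to give the 3R carbinol). After desilylation this should give the hydroxy ester F7. Fráter–Seebach alkylation of its dianion (LiN(iPr)2, 2.2 equiv) with tert-butyl bromoacetate should give the anti succinate F8. Silylation (tBuMe2SiOTf, 2,6-lutidine) gives the silyl ether F9, and iBu2AlH at −78 °C should reduce only the methyl ester to the aldehyde 11.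

**Step 7.** Facial selectivity at C8 may be insufficient, or BF3 may cause loss of the tert-butyl or silyl group. The fallback sets out from 11 and returns at 13 with no new compound. It replaces substrate control by reagent control: methallylboration with B-(2-methylprop-2-en-1-yl)diisopinocampheylborane (from Ipc2BOMe and 2-methylallylmagnesium chloride; Ipc enantiomer matched to the Felkin sense) at −78 °C, followed by oxidative work-up.

## Further compounds

F1 | step 18 | (3S,4R,5S)-4-[(1S,2Z)-1-[(tert-butyldimethylsilyl)oxy]-6-hydroxy-3-methylhex-2-en-4-yn-1-yl]-3-[(dimethylamino)methyl]-5-(2-oxopropyl)oxolan-2-one | CC(=O)C[C@@H]1OC(=O)[C@H](CN(C)C)[C@H]1[C@@H](O[Si](C)(C)C(C)(C)C)/C=C(/C)C#CCO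
F2 | step 18 | ynal from F1 (6-oxo in place of 6-hydroxy) | CC(=O)C[C@@H]1OC(=O)[C@H](CN(C)C)[C@H]1[C@@H](O[Si](C)(C)C(C)(C)C)/C=C(/C)C#CC=O
F3 | step 18 | ten-membered C1,C10-diol (C1 carbinol configuration not controlled, 10S) with C6 silyl ether | C[C@]1(O)C[C@@H]2OC(=O)[C@H](CN(C)C)[C@H]2[C@@H](O[Si](C)(C)C(C)(C)C)/C=C(/C)C#CC1O
F4 | step 18 | ten-membered α'-hydroxy ynone with C6 silyl ether | C[C@]1(O)C[C@@H]2OC(=O)[C@H](CN(C)C)[C@H]2[C@@H](O[Si](C)(C)C(C)(C)C)/C=C(/C)C#CC1=O
F5 | step 18 | C6 tert-butyldimethylsilyl ether of the bicyclic furanone amino lactone | CN(C)C[C@H]1C(=O)O[C@H]2C[C@]3(C)OC(=CC3=O)/C(C)=C\[C@H](O[Si](C)(C)C(C)(C)C)[C@H]12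
F6 | step 18 | C6 alcohol of the bicyclic furanone amino lactone | CN(C)C[C@H]1C(=O)O[C@H]2C[C@]3(C)OC(=CC3=O)/C(C)=C\[C@H](O)[C@H]12
F7 | step 4 | methyl (3R,4Z)-3-hydroxy-5-iodohex-4-enoate | I/C(C)=C\[C@H](O)CC(=O)OC
F8 | step 4 | 4-tert-butyl 1-methyl (2S)-2-[(1R,2Z)-1-hydroxy-3-iodobut-2-en-1-yl]butanedioate | I/C(C)=C\[C@H](O)[C@H](CC(=O)OC(C)(C)C)C(=O)OC
F9 | step 4 | 4-tert-butyl 1-methyl (2S)-2-[(1R,2Z)-1-[(tert-butyldimethylsilyl)oxy]-3-iodobut-2-en-1-yl]butanedioate | I/C(C)=C\[C@H](O[Si](C)(C)C(C)(C)C)[C@H](CC(=O)OC(C)(C)C)C(=O)OC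
F0 | step 7 | none | none
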